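**Retrosynthetic overview**

1. The target is numbered as a daucane: C1 is the quaternary ring-fusion carbon with CH3-15, C4 the carbinol with isopropyl, C5 the ring-fusion CH, C6 the ester carbon, C7 the carbinol, C8/C9 the epoxide (CH3-14 on C8), C10 the CH2; ring A is the cyclopentane, ring B the cycloheptane, β is the face of CH3-15. Last operations: α-epoxidation of C8=C9, aroylation of O6, and the 7β-OH made from a 9α-OH by SN2 selenation and [2,3] shift.
2. Key disconnection: C9–C10 and C1–C5 together, by an intramolecular oxidopyrylium–alkene [5+2] cycloaddition that closes ring A and ring B at once from a monocyclic pyranone. The C5–O–C9 oxygen bridge is a temporary ring, cut at C5–O with SmI2.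
3. Feature that allows it: the five contiguous ring B carbons C5–C6–C7–C8–C9 (O on C6 and C9, C7/C8 oxidised) are the C2–C6 unit of a 3-oxidopyrylium. The C1–C10 unit that spans C5 and C9 is a 1,1-disubstituted alkene held on C5 by the chain C4–C3–C2 of ring A, and the C4 hydroxyl hydrogen-bonds to the oxido oxygen and steers the face.
4. The pyranone comes from an Achmatowicz rearrangement of a 4-methylfuran-2-yl carbinol; the quaternary carbinol C4 comes from (R)-2-hydroxy-3-methylbutanoic acid by dioxolanone alkylation (self-regeneration of the stereocentre).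
5. Ring order: furan → pyranone → rings A and B in one step → oxygen bridge opened → epoxide ring last.

Key step: step 9

Remark: compounds 1, 3, 7 and 24 are taken as purchasable; names of the bicyclic and tricyclic intermediates use the daucane locants and α/β descriptors defined above.

**Route**

Step 1
Reactants: 1 (R)-2-hydroxy-3-methylbutanoic acid
Product: 2 (2R,5R)-2-tert-butyl-5-(propan-2-yl)-1,3-dioxolan-4-one
Conditions: pivalaldehyde, TsOH·H2O (cat.), H2SO4 (cat.), pentane, reflux, Dean–Stark; cis isomer by crystallisation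
Reagents that add atoms: pivalaldehyde, CC(C)(C)C=O
Why: Acid-catalysed acetalisation of an α-hydroxy acid; the acetal carbon is set under thermodynamic control cis to the isopropyl group and the carbinol centre is untouched.

Step 2
Reactants: 3 3-methylbut-3-en-1-ol
Product: 4 3-methylbut-3-en-1-yl trifluoromethanesulfonate
Conditions: Tf2O, 2,6-lutidine, CH2Cl2, −78 °C; used at once without purification
Reagents that add atoms: trifluoromethanesulfonic anhydride, O=S(=O)(OS(=O)(=O)C(F)(F)F)C(F)(F)F
Why: O-Sulfonylation of a primary alcohol; a triflate is chosen because the hindered enolate of step 3 needs an electrophile that reacts at −78 °C.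

Step 3
Reactants: 2 (2R,5R)-2-tert-butyl-5-(propan-2-yl)-1,3-dioxolan-4-one; 4 3-methylbut-3-en-1-yl trifluoromethanesulfonate
Product: 6 (2R,5R)-2-tert-butyl-5-(3-methylbut-3-en-1-yl)-5-(propan-2-yl)-1,3-dioxolan-4-one, via lithium enolate 5 (not isolated)
Conditions: LiN(iPr)2, THF, −78 °C; then 4, −78 → −40 °C
Reagents that add atoms: none
Why: Enolate alkylation of the dioxolanone (self-regeneration of the stereocentre): the acetal centre sends the triflate to the face trans to tert-butyl, so the chain takes the place of the former hydrogen with retention and the quaternary carbinol (C4 of the target) is set.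

Step 4
Reactants: 7 3-methylfuran
Product: 8 2-bromo-3-methylfuran
Conditions: N-bromosuccinimide, DMF, 0 °C → rt, dark
Reagents that add atoms: N-bromosuccinimide, O=C1CCC(=O)N1Br
Why: Electrophilic bromination of the furan goes to the α-position activated by the adjacent methyl group; the bromine is a removable blocking group for step 5.

Step 5
Reactants: 8 2-bromo-3-methylfuran; 6 (2R,5R)-2-tert-butyl-5-(3-methylbut-3-en-1-yl)-5-(propan-2-yl)-1,3-dioxolan-4-one
Product: 12 (2R)-2-hydroxy-5-methyl-1-(4-methylfuran-2-yl)-2-(propan-2-yl)hex-5-en-1-one, via furyllithium 9 (not isolated), via bromo hemiketal alkoxide 10 (not isolated), via lithiated hemiketal alkoxide 11 (not isolated)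
Conditions: LiN(iPr)2, THF, −78 °C, 8; then 6, −78 °C; then n-BuLi, −78 °C; MeOH, then aq. NH4Cl, rt
Reagents that add atoms: none
Why: α-Lithiation of the bromofuran can occur only at the free α-carbon, single addition of the aryllithium to the non-enolisable lactone carbonyl gives a cyclic lithium hemiketal that should persist at −78 °C, bromine–lithium exchange and protonation then remove the blocking bromine, and aqueous work-up opens the hemiketal with loss of pivalaldehyde; no stereocentre is formed and the quaternary centre is not touched.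

Step 6
Reactants: 12 (2R)-2-hydroxy-5-methyl-1-(4-methylfuran-2-yl)-2-(propan-2-yl)hex-5-en-1-one
Product: 13 (1RS,2R)-5-methyl-1-(4-methylfuran-2-yl)-2-(propan-2-yl)hex-5-ene-1,2-diol
Conditions: NaBH4, MeOH, 0 °C → rt
Reagents that add atoms: none
Why: Borohydride reduction of an aryl ketone; the new carbinol centre is left uncontrolled on purpose because it becomes sp2 again in step 9.

Step 7
Reactants: 13 (1RS,2R)-5-methyl-1-(4-methylfuran-2-yl)-2-(propan-2-yl)hex-5-ene-1,2-diol
Product: 14 6-hydroxy-2-[(3R)-3-hydroxy-2,6-dimethylhept-6-en-3-yl]-5-methyl-2H-pyran-3(6H)-one (isomers at C2 and C6 of the pyranone)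
Conditions: N-bromosuccinimide, NaHCO3, NaOAc, THF/H2O 4:1, 0 °C
Reagents that add atoms: water, O
Why: Achmatowicz rearrangement: the electron-rich furan is oxidised much faster than the isolated 1,1-disubstituted alkene, and the ene-dione closes through the secondary furfuryl oxygen to the six-membered hemiacetal while the tertiary hydroxyl stays free; the two new centres need no control.

Step 8
Reactants: 14 6-hydroxy-2-[(3R)-3-hydroxy-2,6-dimethylhept-6-en-3-yl]-5-methyl-2H-pyran-3(6H)-one
Product: 15 6-[(3R)-3-hydroxy-2,6-dimethylhept-6-en-3-yl]-3-methyl-5-oxo-5,6-dihydro-2H-pyran-2-yl acetate (isomer mixture)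
Conditions: Ac2O, pyridine, DMAP (cat.), CH2Cl2, 0 °C
Reagents that add atoms: acetic anhydride, CC(=O)OC(C)=O
Why: Acylation of the hemiacetal hydroxyl, the only unhindered OH (the tertiary alcohol should not react), installs the leaving group for ylide formation; all diastereomers are carried on together.

Step 9
Reactants: 15 6-[(3R)-3-hydroxy-2,6-dimethylhept-6-en-3-yl]-3-methyl-5-oxo-5,6-dihydro-2H-pyran-2-yl acetate
Product: 17 5α,9α-epoxy-4β-hydroxydauc-7-en-6-one (oxygen-bridged cycloadduct), via oxidopyrylium ylide 16 (not isolated)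
Conditions: DBU, toluene (0.01 M), 80 °C
Reagents that add atoms: none
Why: DBU removes the proton next to the ketone and acetate leaves, so every stereoisomer of 15 (either configuration at the former carbinol carbon and at the acetal carbon) is funnelled into the same planar 3-oxidopyrylium 16, which adds through its termini C5 and C9 across the tethered C1=C10 double bond in a thermal [5+2] (4π + 2π) cycloaddition; the closest known reaction is the intramolecular oxidopyrylium–alkene cycloaddition of ylides that carry a pent-4-enyl chain on C2. Ring A closes as a five-membered ring by the C1–C5 bond (the three-atom chain C4–C3–C2 forces the internal alkene carbon onto C5) and ring B closes as the seven-membered carbocycle by the C9–C10 bond, the pyran oxygen remaining as a bridge between C5 and C9. Bond formation should be asynchronous and polarity-matched, the CH2 end (C10) attacking the oxocarbenium-like C9 while the enolate carbon C5 collapses onto the cation-like tertiary C1, which is why two fully substituted carbons can be joined. C1, C5 and C9 are fixed relative to one another by the tether, which can reach from the bridgehead only to the exo position of C1, so CH3-15 is endo and anti to the oxygen bridge (the later trans ring fusion). The face of the ylide, and so the configuration of these centres relative to C4, is chosen by the C4 stereocentre: the tertiary hydroxyl lies in the ring plane, hydrogen-bonded to the oxido oxygen on C6, the isopropyl group then occupies one face and the alkene adds from the other, which gives the 4β-OH/15β-CH3 relationship. The selectivities needed are this facial one and cycloaddition in preference to ylide dimerisation or capture of the hydroxyl; the hydrogen bond and high dilution are meant to secure them, and the hydroxyl cannot add to C9 of the ylide because that would create a bridgehead enolate.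

Step 10
Reactants: 17 5α,9α-epoxy-4β-hydroxydauc-7-en-6-one
Product: 19 5α,9α-epoxy-4β-hydroxydauc-8(14)-en-6-one, via dipotassium dienolate 18 (not isolated)
Conditions: KN(SiMe3)2 (2.2 equiv), THF, −78 °C; then AcOH, −78 °C
Reagents that add atoms: none
Why: Kinetic deconjugation: the C14 methyl carries the only removable γ-hydrogens (C5 has no hydrogen, C9 is a bridgehead) and α-protonation of the dienolate at C7 gives the β,γ-unsaturated ketone; this takes the C7=C8 π bond out of conjugation so that electron transfer in step 11 can break only the C5–O bond and not the vinylogous C9–O bond.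

Step 11
Reactants: 19 5α,9α-epoxy-4β-hydroxydauc-8(14)-en-6-one
Product: 21 4β,9α-dihydroxydauc-7-en-6-one, via deconjugated diol 20 (not isolated)
Conditions: SmI2 (2.5 equiv), MeOH, THF, −78 °C; aqueous work-up; then DBU (0.2 equiv), CH2Cl2, 0 °C
Reagents that add atoms: none
Why: Samarium diiodide reduction of an α-alkoxy ketone breaks the C5–O bond next to the ketyl; the samarium enolate should be protonated at C5 on the α face that the oxygen has just left (also the more stable trans ring fusion, with C6 anti to the isopropyl group), and catalytic DBU then moves the exocyclic double bond back into conjugation through the doubly activated C7–H.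

Step 12
Reactants: 21 4β,9α-dihydroxydauc-7-en-6-one
Product: 22 4β-hydroxy-9β-(phenylselanyl)dauc-7-en-6-one
Conditions: N-(phenylselanyl)phthalimide, n-Bu3P, THF, −20 → 0 °C
Reagents that add atoms: N-(phenylselanyl)phthalimide, O=C1c2ccccc2C(=O)N1[Se]c1ccccc1
Why: Phosphine-mediated selenation (Grieco–Nicolaou conditions): the secondary allylic hydroxyl is activated as an alkoxyphosphonium ion and displaced by phenylselenolate in an SN2 step with inversion (9α-OH to 9β-Se), the tertiary hydroxyl is inert, and conjugation with the ketone keeps the selenide at C9.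

Step 13
Reactants: 22 4β-hydroxy-9β-(phenylselanyl)dauc-7-en-6-one
Product: 23 9β-(phenylselanyl)dauc-7-ene-4β,6α-diol
Conditions: Me4NBH(OAc)3, MeCN/AcOH 1:1, −20 °C
Reagents that add atoms: none
Why: Saksena–Evans reduction: the acetoxyborohydride bound to the 4β-hydroxyl delivers hydride within the molecule to the β face of the C6 carbonyl (1,2-reduction only), which sets the 6α-hydroxyl anti to the C4 oxygen.

Step 14
Reactants: 23 9β-(phenylselanyl)dauc-7-ene-4β,6α-diol; 24 4-[(tert-butyldimethylsilyl)oxy]benzoic acid
Product: 25 4β-hydroxy-9β-(phenylselanyl)dauc-7-en-6α-yl 4-[(tert-butyldimethylsilyl)oxy]benzoate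
Conditions: DCC, DMAP, CH2Cl2, rt
Reagents that add atoms: none
Why: Steglich esterification of the only acylable hydroxyl (the tertiary alcohol should not react); the ester is placed on O6 before any oxygen exists on C7, so no regiochemical question arises.

Step 15
Reactants: 25 4β-hydroxy-9β-(phenylselanyl)dauc-7-en-6α-yl 4-[(tert-butyldimethylsilyl)oxy]benzoate
Product: 28 4β,7β-dihydroxydauc-8-en-6α-yl 4-[(tert-butyldimethylsilyl)oxy]benzoate, via allyl selenoxide 26 (not isolated), via allyl selenenate 27 (not isolated)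
Conditions: H2O2 (30% aq.), pyridine, CH2Cl2, 0 °C → rt
Reagents that add atoms: hydrogen peroxide, OO
Why: Oxidation of the selenide to the selenoxide triggers a suprafacial [2,3]-sigmatropic shift (selenium analogue of the Mislow–Evans rearrangement): oxygen is delivered to C7 on the β face on which selenium sat at C9, the double bond moves to C8=C9 and the selenenate is hydrolysed, so the 7β-hydroxyl is set by transfer of chirality from C9.

Step 16
Reactants: 28 4β,7β-dihydroxydauc-8-en-6α-yl 4-[(tert-butyldimethylsilyl)oxy]benzoate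
Product: 29 4β-hydroxy-7β-[(triethylsilyl)oxy]dauc-8-en-6α-yl 4-[(tert-butyldimethylsilyl)oxy]benzoate
Conditions: Et3SiOTf, 2,6-lutidine, CH2Cl2, −78 °C
Reagents that add atoms: triethylsilyl trifluoromethanesulfonate, CC[Si](CC)(CC)OS(=O)(=O)C(F)(F)F
Why: Silylation of the secondary allylic hydroxyl (the hindered tertiary one should be left) removes the hydroxyl that would guide a peracid to the β face and adds bulk on that face.

Step 17
Reactants: 29 4β-hydroxy-7β-[(triethylsilyl)oxy]dauc-8-en-6α-yl 4-[(tert-butyldimethylsilyl)oxy]benzoate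
Product: 30 8α,9α-epoxy-4β-hydroxy-7β-[(triethylsilyl)oxy]daucan-6α-yl 4-[(tert-butyldimethylsilyl)oxy]benzoate
Conditions: mCPBA, NaHCO3, CH2Cl2, 0 °C
Reagents that add atoms: 3-chloroperbenzoic acid, O=C(OO)c1cccc(Cl)c1
Why: Prilezhaev epoxidation of the trisubstituted alkene from the α face, because the β face is screened at C8 by the 7β-silyloxy group and at C9 by the angular methyl on C1 (as in the α-epoxidation of steroid 2-enes); C8 and C9 are set together.

Step 18
Reactants: 30 8α,9α-epoxy-4β-hydroxy-7β-[(triethylsilyl)oxy]daucan-6α-yl 4-[(tert-butyldimethylsilyl)oxy]benzoate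
Product: 31 8α,9α-epoxy-4β,7β-dihydroxydaucan-6α-yl 4-hydroxybenzoate (CNP0290052.1)
Conditions: Bu4NF, AcOH, THF, 0 °C → rt
Reagents that add atoms: none
Why: Fluoride-mediated desilylation removes the aryl and the secondary silyl ether; buffering with acetic acid should keep the ester and the epoxide intact.

**Compound list**

1 | (R)-2-hydroxy-3-methylbutanoic acid | CC(C)[C@@H](O)C(=O)O | starting material
2 | (2R,5R)-2-tert-butyl-5-(propan-2-yl)-1,3-dioxolan-4-one | CC(C)[C@H]1O[C@@H](C(C)(C)C)OC1=O | intermediate
3 | 3-methylbut-3-en-1-ol | C=C(C)CCO | starting material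
4 | 3-methylbut-3-en-1-yl trifluoromethanesulfonate | C=C(C)CCOS(=O)(=O)C(F)(F)F | intermediate
5 | lithium enolate of 2 (2R) | CC(C)C1=C(O[Li])O[C@H](C(C)(C)C)O1 | intermediate
6 | (2R,5R)-2-tert-butyl-5-(3-methylbut-3-en-1-yl)-5-(propan-2-yl)-1,3-dioxolan-4-one | CC(C)[C@@]1(CCC(C)=C)O[C@@H](C(C)(C)C)OC1=O | intermediate
7 | 3-methylfuran | Cc1ccoc1 | starting material
8 | 2-bromo-3-methylfuran | Cc1ccoc1Br | intermediate
9 | (5-bromo-4-methylfuran-2-yl)lithium | [Li]c1cc(C)c(Br)o1 | intermediate
10 | lithium (2R,5R)-4-(5-bromo-4-methylfuran-2-yl)-2-tert-butyl-5-(3-methylbut-3-en-1-yl)-5-(propan-2-yl)-1,3-dioxolan-4-olate (C4 epimers) | CC(C)[C@@]1(CCC(C)=C)O[C@@H](C(C)(C)C)OC1(O[Li])c1cc(C)c(Br)o1 | intermediate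
11 | lithium (2R,5R)-2-tert-butyl-4-(5-lithio-4-methylfuran-2-yl)-5-(3-methylbut-3-en-1-yl)-5-(propan-2-yl)-1,3-dioxolan-4-olate (C4 epimers) | CC(C)[C@@]1(CCC(C)=C)O[C@@H](C(C)(C)C)OC1(O[Li])c1cc(C)c([Li])o1 | intermediate
12 | (2R)-2-hydroxy-5-methyl-1-(4-methylfuran-2-yl)-2-(propan-2-yl)hex-5-en-1-one | CC(C)[C@](O)(CCC(C)=C)C(=O)c1cc(C)co1 | intermediate
13 | (1RS,2R)-5-methyl-1-(4-methylfuran-2-yl)-2-(propan-2-yl)hex-5-ene-1,2-diol | CC(C)[C@](O)(CCC(C)=C)C(O)c1cc(C)co1 | intermediate
14 | 6-hydroxy-2-[(3R)-3-hydroxy-2,6-dimethylhept-6-en-3-yl]-5-methyl-2H-pyran-3(6H)-one | CC(C)[C@](O)(CCC(C)=C)C1OC(O)C(C)=CC1=O | intermediate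
15 | 6-[(3R)-3-hydroxy-2,6-dimethylhept-6-en-3-yl]-3-methyl-5-oxo-5,6-dihydro-2H-pyran-2-yl acetate | CC(C)[C@](O)(CCC(C)=C)C1OC(OC(C)=O)C(C)=CC1=O | intermediate
16 | 2-[(3R)-3-hydroxy-2,6-dimethylhept-6-en-3-yl]-5-methylpyrylium-3-olate | CC(C)[C@](O)(CCC(C)=C)c1[o+]cc(C)cc1[O-] | intermediate
17 | 5α,9α-epoxy-4β-hydroxydauc-7-en-6-one | CC(C)[C@]1(O)CC[C@]2(C)C[C@@H]3O[C@]12C(=O)C=C3C | intermediate
18 | dipotassium alkoxide dienolate of 17 | CC(C)[C@]1(O[K])CC[C@]2(C)C[C@@H]3O[C@]12C(O[K])=CC3=C | intermediate
19 | 5α,9α-epoxy-4β-hydroxydauc-8(14)-en-6-one | CC(C)[C@]1(O)CC[C@]2(C)C[C@@H]3O[C@]12C(=O)CC3=C | intermediate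
20 | 4β,9α-dihydroxydauc-8(14)-en-6-one | CC(C)[C@]1(O)CC[C@]2(C)C[C@H](O)C(=C)CC(=O)[C@@H]12 | intermediate
21 | 4β,9α-dihydroxydauc-7-en-6-one | CC(C)[C@]1(O)CC[C@]2(C)C[C@H](O)C(C)=CC(=O)[C@@H]12 | intermediate
22 | 4β-hydroxy-9β-(phenylselanyl)dauc-7-en-6-one | CC(C)[C@]1(O)CC[C@]2(C)C[C@@H]([Se]c3ccccc3)C(C)=CC(=O)[C@@H]12 | intermediate
23 | 9β-(phenylselanyl)dauc-7-ene-4β,6α-diol | CC(C)[C@]1(O)CC[C@]2(C)C[C@@H]([Se]c3ccccc3)C(C)=C[C@H](O)[C@@H]12 | intermediate
24 | 4-[(tert-butyldimethylsilyl)oxy]benzoic acid | CC(C)(C)[Si](C)(C)Oc1ccc(cc1)C(=O)O | starting material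
25 | 4β-hydroxy-9β-(phenylselanyl)dauc-7-en-6α-yl 4-[(tert-butyldimethylsilyl)oxy]benzoate | CC(C)[C@]1(O)CC[C@]2(C)C[C@@H]([Se]c3ccccc3)C(C)=C[C@H](OC(=O)c3ccc(O[Si](C)(C)C(C)(C)C)cc3)[C@@H]12 | intermediate
26 | 9β-selenoxide of 25 | CC(C)[C@]1(O)CC[C@]2(C)C[C@@H]([Se](=O)c3ccccc3)C(C)=C[C@H](OC(=O)c3ccc(O[Si](C)(C)C(C)(C)C)cc3)[C@@H]12 | intermediate
27 | 7β-O-phenylselenenate of 28 | CC(C)[C@]1(O)CC[C@]2(C)CC=C(C)[C@@H](O[Se]c3ccccc3)[C@H](OC(=O)c3ccc(O[Si](C)(C)C(C)(C)C)cc3)[C@@H]12 | intermediate
28 | 4β,7β-dihydroxydauc-8-en-6α-yl 4-[(tert-butyldimethylsilyl)oxy]benzoate | CC(C)[C@]1(O)CC[C@]2(C)CC=C(C)[C@@H](O)[C@H](OC(=O)c3ccc(O[Si](C)(C)C(C)(C)C)cc3)[C@@H]12 | intermediate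
29 | 4β-hydroxy-7β-[(triethylsilyl)oxy]dauc-8-en-6α-yl 4-[(tert-butyldimethylsilyl)oxy]benzoate | CC(C)[C@]1(O)CC[C@]2(C)CC=C(C)[C@@H](O[Si](CC)(CC)CC)[C@H](OC(=O)c3ccc(O[Si](C)(C)C(C)(C)C)cc3)[C@@H]12 | intermediate
30 | 8α,9α-epoxy-4β-hydroxy-7β-[(triethylsilyl)oxy]daucan-6α-yl 4-[(tert-butyldimethylsilyl)oxy]benzoate | CC(C)[C@]1(O)CC[C@]2(C)C[C@@H]3O[C@]3(C)[C@@H](O[Si](CC)(CC)CC)[C@H](OC(=O)c3ccc(O[Si](C)(C)C(C)(C)C)cc3)[C@H]21 | intermediate
31 | 8α,9α-epoxy-4β,7β-dihydroxydaucan-6α-yl 4-hydroxybenzoate (CNP0290052.1) | CC(C)[C@]1(O)CC[C@]2(C)C[C@@H]3O[C@]3(C)[C@@H](O)[C@H](OC(=O)c3ccc(O)cc3)[C@H]21 | target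

**Step count**

Total step count: 18. Longest linear sequence: 16 steps (1, 3, 5–18); steps 2 and 4 are side branches.

**Steps most likely to fail, with fallbacks**

Step 9 (key step). What may go wrong: loss of facial control if the internal hydrogen bond is broken up by the amine salt, capture of the C5-protonated cation by the free tertiary hydroxyl to give a bicyclic ketal, and dimerisation of the ylide because the alkene is hindered. Fallback: the hydroxyl is masked and the face is then controlled by A(1,3) strain instead of a hydrogen bond. Setting out from 15, silylation with 1-(trimethylsilyl)imidazole in CH2Cl2 should give the trimethylsilyl ether acetate F1. Treatment of F1 with DBU in dilute toluene at 80 °C should give the silylated cycloadduct F2; here the isopropyl group is expected to avoid the in-plane site that flanks the oxido oxygen, which leads to the same face. Methanolysis of F2 (K2CO3, MeOH, 0 °C) returns to the route at 17.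

Step 3. What may go wrong: decomposition of the thermally labile, hindered enolate before it is alkylated, elimination of the homoallylic electrophile to isoprene, and ionisation of the triflate. Fallback: the chain is introduced by conjugate addition instead of substitution. Setting out from 2, the enolate 5 is added at −78 °C to 3-(trimethylsilyl)but-3-en-2-one, an acceptor made for hindered aprotic enolates, to give the α-silyl ketone F3 (again trans to tert-butyl). Desilylation with Bu4NF/AcOH gives the methyl ketone F4, and ketone-selective methylenation (Zn, CH2Br2, TiCl4, THF) comes back to the route at 6.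

Step 5. What may go wrong: collapse of the tetrahedral intermediate during the reaction followed by a second addition of the aryllithium, and incomplete bromine–lithium exchange in the presence of the hemiketal. Fallback: the furan is added to an aldehyde instead of the lactone. Setting out from 6, reduction with LiAlH4 (THF, 0 °C) gives the diol F5, and oxidation of the primary alcohol (TEMPO, PhI(OAc)2, CH2Cl2) gives the α-hydroxy aldehyde F6. Addition of furyllithium 9 (2.2 equiv, −78 °C) gives the bromo diol F7 as its dilithium alkoxide, which is inert to the exchange; n-BuLi and then MeOH in the same flask remove the bromine and come back to the route at 13, so that steps 5 and 6 are replaced.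

**Further compounds**

F1 | step 9 | 6-{(3R)-2,6-dimethyl-3-[(trimethylsilyl)oxy]hept-6-en-3-yl}-3-methyl-5-oxo-5,6-dihydro-2H-pyran-2-yl acetate | CC(C)[C@](O[Si](C)(C)C)(CCC(C)=C)C1OC(OC(C)=O)C(C)=CC1=O
F2 | step 9 | 5α,9α-epoxy-4β-[(trimethylsilyl)oxy]dauc-7-en-6-one | CC(C)[C@]1(O[Si](C)(C)C)CC[C@]2(C)C[C@@H]3O[C@]12C(=O)C=C3C
F3 | step 3 | (2R,5R)-2-tert-butyl-5-[3-oxo-2-(trimethylsilyl)butyl]-5-(propan-2-yl)-1,3-dioxolan-4-one | CC(C)[C@@]1(CC(C(C)=O)[Si](C)(C)C)O[C@@H](C(C)(C)C)OC1=O
F4 | step 3 | (2R,5R)-2-tert-butyl-5-(3-oxobutyl)-5-(propan-2-yl)-1,3-dioxolan-4-one | CC(C)[C@@]1(CCC(C)=O)O[C@@H](C(C)(C)C)OC1=O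
F5 | step 5 | (2R)-5-methyl-2-(propan-2-yl)hex-5-ene-1,2-diol | CC(C)[C@](O)(CCC(C)=C)CO
F6 | step 5 | (2R)-2-hydroxy-5-methyl-2-(propan-2-yl)hex-5-enal | CC(C)[C@](O)(CCC(C)=C)C=O
F7 | step 5 | (1RS,2R)-1-(5-bromo-4-methylfuran-2-yl)-5-methyl-2-(propan-2-yl)hex-5-ene-1,2-diol | CC(C)[C@](O)(CCC(C)=C)C(O)c1cc(C)c(Br)o1
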